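**Quick number.** The slowness of the violet run shaped my reply: at 70 °C it held 30.0% bis adduct after 5.00 h, so I expected your flasks still to be climbing at 6.0 h. Your hunch, that the four would finish within 1.5 percentage points of each other since each gets the same charges, I therefore did not share.

| flask | substrate | reagent | scavenger | temperature | remark | time |
|---|---|---|---|---|---|---|
| blue | 30 mM | 36 mM | 45 mM | 55 °C | run made earlier |  |
| violet | 20 mM | 36 mM | 45 mM | 70 °C | run made earlier |  |
| teal | 45 mM | 36 mM | 45 mM | 55 °C | run made earlier |  |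
| ochre | 30 mM | 18 mM | 45 mM | 70 °C | run made earlier |  |
| dawn | 30 mM | 36.0 mM (fed, over 2.5 h) | 45.0 mM | 70 °C | all else is in the flask from the start; the feed brings no volume worth counting | 6.0 h |
| spring | 30 mM | 36.0 mM | 45.0 mM | 70 °C | everything together at the start | 6.0 h |
| winter | 30 mM | 36.0 mM (fed, over 2.5 h) | 45.0 mM |  | the addition at 30 °C, then warmed to 70 °C; the feed brings no volume worth counting | 6.0 h |
| autumn | 30 mM (fed, over 2.5 h) | 36.0 mM | 45.0 mM | 70 °C | all else is in the flask from the start; the feed brings no volume worth counting | 6.0 h |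

- blue (time / h: bis adduct / %, mono adduct / %): 2.00: 1.1, 8.6; 3.00: 2.8, 8.1; 5.00: 4.7, 11.7; 6.00: 8.9, 12.1; 8.00: 9.9, 13.0; 10.0: 13.2, 15.0; 12.0: 16.5, 14.0
- violet (time / h: bis adduct / %, mono adduct / %): 0.667: 1.9, 7.3; 1.33: 4.8, 12.3; 2.00: 11.8, 13.5; 3.00: 17.4, 11.8; 4.00: 22.8, 14.0; 5.00: 30.0, 11.1
- teal (time / h: bis adduct / %, mono adduct / %): 0.833: 0, 2.8; 1.33: 1.3, 4.5; 2.00: 1.0, 6.8; 3.00: 1.5, 7.9; 4.00: 5.4, 11.2; 6.00: 6.4, 11.0; 10.0: 11.6, 12.7
- ochre (time / h: bis adduct / %, mono adduct / %): 1.00: 0.9, 6.1; 2.00: 3.3, 8.3; 3.00: 4.0, 9.3; 4.00: 7.6, 12.6; 5.00: 9.9, 12.0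

(each reading ± 1 percentage point)



1. the flask that comes out highest in amount of bis adduct, in percent of the substrate charged; "all alike" if 1.5 percentage points covers them all (dawn / spring / winter / autumn / all alike)
2. amount of bis adduct at the end, in percent of the substrate charged, dawn
3. amount of bis adduct at the end, in percent of the substrate charged, spring
4. amount of bis adduct at the end, in percent of the substrate charged, winter
5. amount of bis adduct at the end, in percent of the substrate charged, autumn

**Feed lag.** In violet, bis adduct climbed close to a straight line, from 11.8% at 2.00 h to 30.0% at 5.00 h, so I took the end value as proportional to working time. A steady feed delivers its average portion late by 1.25 h, which is half the feed time, and I treated this as a dead time and called it the feed lag. That left dawn 79.2% of the working time of spring, and autumn carried the same lag.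

**The forecast.** It gave spring 29%, dawn 24.3%, autumn 25% and winter 19%, with spring highest, on the ground that “slow feeding merely costs exposure time”. My lag applied to its spring figure gave dawn 23.0%, which is lower than its own 24.3%.

**The flasks.** Of the four, spring came out highest at 26.8%, with autumn at 22.8%, dawn at 22.5% and winter at 17.7%.

    substrate + reagent → mono adduct + released group (k = 4.60 M⁻¹ h⁻¹, Ea = 77.0 kJ mol⁻¹)
    substrate + reagent → other mono adduct + released group (k = 3.00 M⁻¹ h⁻¹, Ea = 60.0 kJ mol⁻¹)
    reagent + mono adduct → bis adduct + released group (k = 18.0 M⁻¹ h⁻¹, Ea = 82.0 kJ mol⁻¹)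
    reagent + other mono adduct → bis adduct + released group (k = 2.50 M⁻¹ h⁻¹, Ea = 76.0 kJ mol⁻¹)
    substrate + released group ⇌ idle adduct, settled at all times (K = 24.0 M⁻¹, ΔH = −5.00 kJ mol⁻¹)
    scavenger + released group → scavenged by-product (k = 1200 M⁻¹ h⁻¹, Ea = 56.0 kJ mol⁻¹)
    (constants at 70 °C)

**Lag tested.** The lag took spring's value to 21.2% against dawn's 22.5%, and dawn dosed over 0.250 h reckoned the same way gave 26.2% against its simulated 26.4%. Spring leads autumn by 4.0 points, while spring at 30.9 mM reagent had moved by 5 points. In winter, the half-life of substrate by its step to mono adduct stood at 5.8 h at 3.84 h, longer than the 3.50 h left after the feed. Winter still held 51.5% of its substrate at 6.00 h.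

The numbers in the tables come from a simulation with constants of no real substance, noise included.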